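**Time first.** At 100 °C the six flasks run for 3.0 min, and they differ in their charge of starting material. I have Sunday's flask to reason from.

| flask | starting material | temperature | remark | time |
|---|---|---|---|---|
| Sunday's | 1.1 mM | 100 °C | run made earlier |  |
| west | 2.0 mM | 100 °C |  | 3.0 min |
| south-east | 1.5 mM | 100 °C |  | 3.0 min |
| east | 3.0 mM | 100 °C |  | 3.0 min |
| south | 0.50 mM | 100 °C |  | 3.0 min |
| south-west | 1.0 mM | 100 °C |  | 3.0 min |
| north-west | 0.25 mM | 100 °C |  | 3.0 min |

Sunday's run (percent of the starting material charged)

| time / s | target / % | starting material / % |
|---|---|---|
| 10.0 | 9.5 | 54.8 |
| 12.0 | 10.5 | 49.8 |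
| 20.0 | 14.9 | 32.8 |
| 30.0 | 17.5 | 18.7 |
| 50.0 | 20.2 | 6.8 |
| 60.0 | 21.2 | 3.6 |

(standard deviation of a reading: 1 percentage point)

1. the flasks put in order of amount of target, in percent of the starting material charged, best first, at 3.0 min (west / south-east / east / south / south-west / north-west)
2. the amount of target, in percent of the starting material charged of the flask you put first, at 3.0 min
3. the amount of target, in percent of the starting material charged of the flask you put last, at 3.0 min

- the numbers in the tables scatter by 1 percentage point (one standard deviation)
- a reading or a percentage of target counts all its forms, free or not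

**The clock.** On Sunday, starting material falls first order. The last reading gives 0.0554 s⁻¹, and the first gives 0.0601 s⁻¹. So the half-life is 12.5 s, far shorter than 3.0 min. I therefore count each flask as converted by the asked time.

**Two ways.** What remains is the share. The first way takes the first reading alone: target over starting material consumed gives 0.210. The second way takes the later stretch, from 20.0 s to 60.0 s, and gives 0.216. Different readings give about the same number, so I carry their mean, 0.213, as the share: target made per starting material consumed, the selectivity of the run. But both ways come from a charge of 1.1 mM. Neither can show whether the share moves with [starting material]. My reckoning is therefore flat, 21.3% in each flask, with no ranking.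

**The forecast.** It ranks north-west > south > south-west > south-east > west > east, with 23% first and 20.5% last, and it holds that “selectivity shouldn't depend on concentration”. Its low lies close to Sunday's last reading of 21.2%, taken over. Unlike my flat figure, it ranks the dilute flasks first.

**The result.** The flasks fall in the order north-west > south > south-west > south-east > west > east, from 27.0% down to 13.6%.

    starting material → intermediate A (k = 0.0302 s⁻¹, Ea = 88.0 kJ mol⁻¹)
    intermediate A → side product A (k = 0.0219 s⁻¹, Ea = 103 kJ mol⁻¹)
    starting material ⇌ intermediate B (K = 0.159, k = 0.120 s⁻¹, Ea = 104 kJ mol⁻¹, ΔH = 46.0 kJ mol⁻¹)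
    intermediate B → target (k = 0.164 s⁻¹, Ea = 90.0 kJ mol⁻¹)
    target ⇌ isomer of the product (K = 0.400, k = 0.140 s⁻¹, Ea = 86.0 kJ mol⁻¹, ΔH = −90.0 kJ mol⁻¹)
    starting material + target → side product B (k = 40.5 L mol⁻¹ s⁻¹, Ea = 52.0 kJ mol⁻¹)
    crystals ⇌ target, rate k7*(cs7 - [target]) while solid is left; crystals form when [target] > cs7 (solubility = 0.410 mM, k = 1.08 s⁻¹)
    (constants at 100 °C)

**Where it parts.** A neighbour with north-west's recipe at 1.0 mM sits near Sunday's charge and gives 21.4%, in line with the share. East gives 13.6%, a ratio of 0.638 to the share. The main reason east stays so low is the undoing of intermediate B into starting material. Without that way back, east ends at 62.4% of target instead of 13.6%. A further part is the step from starting material and target to side product B. Its rate carries [starting material], and side product B stands at 31.7% in east against 5.18% in north-west.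

The data stem from a simulated flask with constants of no real substance, and the scatter is random.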